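**Strategy.** The route reads the cross-conjugated α-methylene ketone C7(=CH2)–C8(=O) of the side chain as an opened cyclopropanol whose three ring atoms are C7, the methylene carbon and C8. A titanium-mediated hydroxycyclopropanation therefore joins a C5-vinyl cyclohexene (ring C1–C6) to the ester carbon of a C8–C11 prenyl ester. This makes C7–C8 and a sacrificial C8–CH2 bond in one operation. Palladium then breaks the sacrificial bond and releases the enone. The coupling partner is a (1S,5S,6S) vinylcyclohexenol with C1 silylated and the homoallylic C6 hydroxyl free to anchor titanium. Directed epoxidation, C1 oxidation and a final Schenck ene reaction complete the target.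

Key step: step 9

**Remarks on the chemistry**
- Numbering: the ring is C1 (ketone), C2 (methyl-bearing epoxide carbon), C3 (epoxide CH), C4 (CH2), C5 (CH with side chain) and C6 (CH–O-tiglate). The chain is C7 (=CH2), C8 (C=O), C9=C10 and C11 (C–OOH).
- The target is (2S,3S,5S,6S). With the ring drawn flat, the C5 chain and the epoxide oxygen lie on one face and the C6 oxygen on the other.
- Assumption: Rh/(R)-BINAP is taken to show the same sense of induction on 6-methylcyclohex-2-enone as on cyclohex-2-enone, where the (R)-ligand gives the (R)-3-substituted ketone. If the sense is opposite, the antipodal ligand is used.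
- The two carbinols are distinguished by their order of arrival. C6–O enters as a triethylsilyl ether, C1–O is then capped as the bulkier silyl ether, and the small silyl group is removed. No selective monosilylation of a diol is needed.
- With a free homoallylic hydroxyl, the hydroxycyclopropanation is known to give the trans-1,2-dialkylcyclopropanol, so the cyclopropanol is drawn trans. Any other cyclopropane isomer converges on ring opening.
- The C1 silyl ether is later removed with acidic fluoride, not basic fluoride. This prevents tiglate migration and conjugate addition.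

Step 1
Reactants: 1 6-methylcyclohex-2-en-1-one (racemic); 2 potassium vinyltrifluoroborate
Product: 3 (5R)-5-ethenyl-2-methylcyclohexan-1-one (both C2 epimers)
Conditions: [Rh(cod)2]PF6 (3 mol %), (R)-BINAP (3.3 mol %), toluene/H2O, 100 °C
Reagents that add atoms: none
Why: In this rhodium-catalysed asymmetric 1,4-addition (Hayashi–Miyaura type) the vinylrhodium–BINAP species adds to one enone face under catalyst control and sets C5 as R, and the C2 epimers arising from the racemic enone converge in step 2.

Step 2
Reactants: 3 (5R)-5-ethenyl-2-methylcyclohexan-1-one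
Product: 4 [(5R)-5-ethenyl-2-methylcyclohex-1-en-1-yl]oxytrimethylsilane
Conditions: TMSCl, NaI, Et3N, MeCN, rt
Reagents that add atoms: chlorotrimethylsilane, C[Si](C)(C)Cl
Why: Enol silylation under equilibrating conditions, with iodotrimethylsilane made in situ, favours the more substituted C1=C2 enol ether, which erases the C2 centre and puts the enol ether on the side where the ring alkene is wanted.

Step 3
Reactants: 4 [(5R)-5-ethenyl-2-methylcyclohex-1-en-1-yl]oxytrimethylsilane
Product: 5 (5R)-5-ethenyl-2-methylcyclohex-2-en-1-one
Conditions: Pd(OAc)2 (10 mol %), O2 (1 atm), DMSO, rt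
Reagents that add atoms: none
Why: In this Saegusa–Ito dehydrosilylation the oxa-π-allylpalladium at C2 loses the ring C3 hydrogen by β-hydride elimination to give the endocyclic enone, oxygen returns zerovalent palladium to divalent palladium, and the isolated vinyl group is left alone at this temperature.

Step 4
Reactants: 5 (5R)-5-ethenyl-2-methylcyclohex-2-en-1-one
Product: 7 (5S,6S)-5-ethenyl-2-methyl-6-(triethylsilyloxy)cyclohex-2-en-1-one, via triethylsilyl dienol ether 6 (not isolated)
Conditions: LiN(iPr)2, THF, −78 °C, then TESCl, −78 → 0 °C; solvent change to hexane, filtration; mCPBA, hexane, −15 °C → rt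
Reagents that add atoms: chlorotriethylsilane, CC[Si](CC)(CC)Cl; mCPBA, O=C(OO)c1cccc(Cl)c1
Why: In this Rubottom oxidation of the kinetic cross-conjugated dienol ether the peracid epoxidises the electron-richest C1=C6 bond from the face opposite the C5 vinyl group (C6–O trans to vinyl), and the silyl shift in a non-polar medium, from which 3-chlorobenzoic acid precipitates, keeps the silyl group on the new oxygen.

Step 5
Reactants: 7 (5S,6S)-5-ethenyl-2-methyl-6-(triethylsilyloxy)cyclohex-2-en-1-one
Product: 8 (1S,5S,6S)-5-ethenyl-2-methyl-6-(triethylsilyloxy)cyclohex-2-en-1-ol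
Conditions: NaBH4, CeCl3·7H2O, MeOH, −78 °C
Reagents that add atoms: none
Why: In this Luche 1,2-reduction hydride arrives along the axial trajectory on the face of the axial C5–H and gives the pseudo-equatorial C1 alcohol, cis to the vinyl group and trans to C6–O, in the same sense as the reduction of carvone to cis-carveol.

Step 6
Reactants: 8 (1S,5S,6S)-5-ethenyl-2-methyl-6-(triethylsilyloxy)cyclohex-2-en-1-ol
Product: 9 (1S,5S,6S)-1-(tert-butyldimethylsilyloxy)-5-ethenyl-2-methyl-6-(triethylsilyloxy)cyclohex-2-ene
Conditions: TBSOTf, 2,6-lutidine, CH2Cl2, −78 → 0 °C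
Reagents that add atoms: tert-butyldimethylsilyl triflate, CC(C)(C)[Si](C)(C)OS(=O)(=O)C(F)(F)F
Why: Silylation of a hindered secondary allylic alcohol with a silyl triflate and a non-nucleophilic base forms no free alkoxide, so the neighbouring triethylsilyl group does not migrate.

Step 7
Reactants: 9 (1S,5S,6S)-1-(tert-butyldimethylsilyloxy)-5-ethenyl-2-methyl-6-(triethylsilyloxy)cyclohex-2-ene
Product: 10 (1S,2S,6S)-2-(tert-butyldimethylsilyloxy)-6-ethenyl-3-methylcyclohex-3-en-1-ol (C1 silyl ether and free C6 hydroxyl in target numbering)
Conditions: PPTS (cat.), MeOH/CH2Cl2, 0 °C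
Reagents that add atoms: none
Why: Acid-catalysed methanolysis distinguishes the silyl ethers by size, the triethylsilyl ether being cleaved far faster than the tert-butyldimethylsilyl ether, and the acidic medium excludes silyl migration.

Step 8
Reactants: 11 4-methylpent-3-enoic acid
Product: 12 methyl 4-methylpent-3-enoate
Conditions: MeI, KHCO3, DMF, rt
Reagents that add atoms: iodomethane, CI
Why: O-alkylation of the carboxylate (SN2) under a weak base avoids both the acid that would lactonise 11 and the strong base that would move the alkene into conjugation.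

Step 9
Reactants: 10 (1S,2S,6S)-2-(tert-butyldimethylsilyloxy)-6-ethenyl-3-methylcyclohex-3-en-1-ol; 12 methyl 4-methylpent-3-enoate
Product: 14 (1R,2S)-2-[(1S,5S,6S)-5-(tert-butyldimethylsilyloxy)-6-hydroxy-4-methylcyclohex-3-en-1-yl]-1-(3-methylbut-2-en-1-yl)cyclopropan-1-ol (alkyl groups trans; 7S,8R in target numbering), via tethered titanacyclopropane 13 (not isolated)
Conditions: ClTi(OiPr)3 (1.2 equiv), 12 (2 equiv), THF, rt; c-C6H11MgCl (5 equiv, Et2O) by syringe pump over 2 h; aq. NH4Cl
Reagents that add atoms: none
Why: Two equivalents of the Grignard reagent turn the titanium alkoxide into a cyclohexene titanacyclopropane, and the weakly bound cyclohexene is displaced by the only monosubstituted alkene, the C5 vinyl group, an exchange made intramolecular by the C6 alkoxide that already sits on titanium (13). The ester carbonyl of 12 inserts into one Ti–C bond, methoxide is expelled, and the remaining Ti–C bond adds to the resulting ketone in a 3-exo-trig closure, so that C7–C8 and C8–CH2 are both formed and the three-membered ring C7–CH2–C8 is closed. The closest known reaction is the Kulinkovich hydroxycyclopropanation in its alkene-exchange variant, for which homoallylic alcohols are privileged partners. C7 is set by delivery of titanium to the vinyl face turned towards C6, in the rotamer that eclipses C5–H with the alkene, followed by C–C bond formation with retention, and C8 is set by the bicyclic titanate, which is known to place the two alkyl groups trans rather than in the cis arrangement of untethered alkenes. Both centres become sp2 in step 10, so all cyclopropane isomers are carried forward together. The step needs chemoselective exchange at the vinyl group, secured by the tether and by the inertness of the trisubstituted C2=C3 and C10=C11 alkenes towards titanium, and it needs the acidic C9 protons of 12 to survive, secured by slow addition that keeps free Grignard reagent low.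

Step 10
Reactants: 14 the trans-cyclopropanol
Product: 15 2-[(1S,5S,6S)-5-(tert-butyldimethylsilyloxy)-6-hydroxy-4-methylcyclohex-3-en-1-yl]-6-methylhepta-1,5-dien-3-one
Conditions: Pd(OAc)2 (15 mol %), O2 (1 atm), DMSO/toluene, rt
Reagents that add atoms: none
Why: In this oxidative cyclopropanol opening by divalent palladium the palladium cyclopropoxide undergoes β-carbon elimination at the less substituted C8–CH2 bond, the primary homoenolate loses the C7 hydrogen by β-hydride elimination to give the C7=CH2 enone, and at room temperature without an amine ligand the hindered C6 carbinol should not be oxidised.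

Step 11
Reactants: 15 the C6 hydroxy dienone; 16 tigloyl chloride [(E)-2-methylbut-2-enoyl chloride]
Product: 17 (1S,2S,6S)-2-(tert-butyldimethylsilyloxy)-3-methyl-6-(6-methyl-3-oxohepta-1,5-dien-2-yl)cyclohex-3-en-1-yl (E)-2-methylbut-2-enoate
Conditions: pyridine, DMAP (cat.), CH2Cl2, 0 °C → rt
Reagents that add atoms: none
Why: DMAP-catalysed acylation reaches the only free hydroxyl (any cyclic hemiketal form of 15 drains through the open hydroxy ketone), and the weak amine bases leave the C9 protons and the E-tigloyl geometry untouched.

Step 12
Reactants: 17 the C1 silyl ether C6 tiglate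
Product: 18 (1S,2S,6S)-2-hydroxy-3-methyl-6-(6-methyl-3-oxohepta-1,5-dien-2-yl)cyclohex-3-en-1-yl (E)-2-methylbut-2-enoate
Conditions: HF·pyridine, pyridine, THF, 0 °C → rt
Reagents that add atoms: none
Why: Fluoride desilylation in a weakly acidic medium never generates a free C1 alkoxide, so tiglate migration from C6 to C1, conjugate addition to the C7=CH2 enone and conjugation of the prenyl ketone have no way to start.

Step 13
Reactants: 18 the C1 allylic alcohol
Product: 19 (1R,2R,3S,5S,6S)-2,3-epoxy-1-hydroxy-2-methyl-5-(6-methyl-3-oxohepta-1,5-dien-2-yl)cyclohexan-6-yl (E)-2-methylbut-2-enoate (target numbering; epoxide cis to C1–OH and to the C5 chain)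
Conditions: VO(acac)2 (5 mol %), t-BuOOH (decane), CH2Cl2, 0 °C
Reagents that add atoms: tert-butyl hydroperoxide, CC(C)(C)OO
Why: In this hydroxyl-directed vanadium-catalysed epoxidation the C1 vanadate delivers oxygen to the C2=C3 face syn to C1–OH, which sets C2 and C3, while the undirected prenyl alkene and the electron-poor tiglate and enone alkenes react much more slowly.

Step 14
Reactants: 19 the epoxy alcohol
Product: 20 (2S,3S,5S,6S)-2,3-epoxy-2-methyl-5-(6-methyl-3-oxohepta-1,5-dien-2-yl)-1-oxocyclohexan-6-yl (E)-2-methylbut-2-enoate (target numbering)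
Conditions: Dess–Martin periodinane, NaHCO3, CH2Cl2, 0 °C → rt
Reagents that add atoms: none
Why: Buffered Dess–Martin oxidation converts the secondary epoxy alcohol to the epoxy ketone without opening the epoxide or epimerising C6, whose trans-diequatorial arrangement with C5 is in any case the more stable one.

Step 15
Reactants: 20 the epoxy ketone with the prenyl ketone side chain
Product: 21 CNP0284595.1, (2S,3S,5S,6S)-2,3-epoxy-5-[(4E)-6-hydroperoxy-6-methyl-3-oxohepta-1,4-dien-2-yl]-2-methyl-1-oxocyclohexan-6-yl (E)-2-methylbut-2-enoate (target numbering)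
Conditions: O2, tetraphenylporphyrin (cat.), visible light, CH2Cl2, −20 °C; no reductive work-up
Reagents that add atoms: dioxygen, O=O
Why: In this Schenck ene reaction singlet oxygen attacks only the electron-rich trisubstituted C10=C11 alkene, and abstraction of a C9 hydrogen, favoured because it brings the new alkene into conjugation with C8=O, places the hydroperoxy group on C11 and gives the E-configured C9=C10 bond.

**Compound list**
1 | 6-methylcyclohex-2-en-1-one (racemic) | CC1CCC=CC1=O | starting material
2 | potassium vinyltrifluoroborate | C=C[B-](F)(F)F.[K+] | starting material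
3 | (5R)-5-ethenyl-2-methylcyclohexan-1-one (C2 epimers) | C=C[C@@H]1CCC(C)C(=O)C1 | intermediate
4 | [(5R)-5-ethenyl-2-methylcyclohex-1-en-1-yl]oxytrimethylsilane | C=C[C@@H]1CCC(C)=C(O[Si](C)(C)C)C1 | intermediate
5 | (5R)-5-ethenyl-2-methylcyclohex-2-en-1-one | C=C[C@@H]1CC=C(C)C(=O)C1 | intermediate
6 | triethyl{[(3S)-3-ethenyl-6-methylcyclohexa-1,5-dien-1-yl]oxy}silane | C=C[C@@H]1CC=C(C)C(O[Si](CC)(CC)CC)=C1 | intermediate (not isolated)
7 | (5S,6S)-5-ethenyl-2-methyl-6-(triethylsilyloxy)cyclohex-2-en-1-one | C=C[C@@H]1CC=C(C)C(=O)[C@H]1O[Si](CC)(CC)CC | intermediate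
8 | (1S,5S,6S)-5-ethenyl-2-methyl-6-(triethylsilyloxy)cyclohex-2-en-1-ol | C=C[C@@H]1CC=C(C)[C@H](O)[C@H]1O[Si](CC)(CC)CC | intermediate
9 | (1S,5S,6S)-1-(tert-butyldimethylsilyloxy)-5-ethenyl-2-methyl-6-(triethylsilyloxy)cyclohex-2-ene | C=C[C@@H]1CC=C(C)[C@H](O[Si](C)(C)C(C)(C)C)[C@H]1O[Si](CC)(CC)CC | intermediate
10 | (1S,2S,6S)-2-(tert-butyldimethylsilyloxy)-6-ethenyl-3-methylcyclohex-3-en-1-ol | C=C[C@@H]1CC=C(C)[C@H](O[Si](C)(C)C(C)(C)C)[C@H]1O | intermediate
11 | 4-methylpent-3-enoic acid | CC(C)=CCC(=O)O | starting material
12 | methyl 4-methylpent-3-enoate | COC(=O)CC=C(C)C | intermediate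
13 | C6-alkoxide-tethered isopropoxy titanacyclopropane on C7 and its CH2 | CC(C)O[Ti]12C[C@H]1[C@@H]3CC=C(C)[C@H](O[Si](C)(C)C(C)(C)C)[C@H]3O2 | intermediate (not isolated)
14 | (1R,2S)-2-[(1S,5S,6S)-5-(tert-butyldimethylsilyloxy)-6-hydroxy-4-methylcyclohex-3-en-1-yl]-1-(3-methylbut-2-en-1-yl)cyclopropan-1-ol | CC(C)=CC[C@]1(O)C[C@H]1[C@@H]2CC=C(C)[C@H](O[Si](C)(C)C(C)(C)C)[C@H]2O | intermediate
15 | 2-[(1S,5S,6S)-5-(tert-butyldimethylsilyloxy)-6-hydroxy-4-methylcyclohex-3-en-1-yl]-6-methylhepta-1,5-dien-3-one | C=C(C(=O)CC=C(C)C)[C@@H]1CC=C(C)[C@H](O[Si](C)(C)C(C)(C)C)[C@H]1O | intermediate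
16 | tigloyl chloride | C/C=C(\C)C(=O)Cl | starting material
17 | C1 silyl ether C6 tiglate | C=C(C(=O)CC=C(C)C)[C@@H]1CC=C(C)[C@H](O[Si](C)(C)C(C)(C)C)[C@H]1OC(=O)/C(C)=C/C | intermediate
18 | C1 allylic alcohol C6 tiglate | C=C(C(=O)CC=C(C)C)[C@@H]1CC=C(C)[C@H](O)[C@H]1OC(=O)/C(C)=C/C | intermediate
19 | 2,3-epoxy C1 alcohol C6 tiglate | C=C(C(=O)CC=C(C)C)[C@@H]1C[C@@H]2O[C@]2(C)[C@H](O)[C@H]1OC(=O)/C(C)=C/C | intermediate
20 | 2,3-epoxy C1 ketone C6 tiglate with prenyl ketone chain | C=C(C(=O)CC=C(C)C)[C@@H]1C[C@@H]2O[C@]2(C)C(=O)[C@H]1OC(=O)/C(C)=C/C | intermediate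
21 | CNP0284595.1 | C=C(C(=O)/C=C/C(C)(C)OO)[C@@H]1C[C@@H]2O[C@]2(C)C(=O)[C@H]1OC(=O)/C(C)=C/C | target

**Step count.** The route has 15 steps in total. The longest linear sequence is 14 steps (steps 1–7 and 9–15, from 1 to 21).

**Steps most likely to fail**

1. Step 9.
   - What may go wrong: titanium may transfer slowly from cyclohexene to the α-branched vinyl group. The Grignard reagent may enolise the doubly activated C9 protons of 12. The silyl group may migrate between the C1 and C6 oxygens under the basic conditions.
   - Fallback, from 10 back to 14: the union is made intramolecular. Compound 10 is esterified at C6–OH with acid 11 (DCC, DMAP, CH2Cl2) to give the C6 4-methylpent-3-enoate of 10 F1.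
   - Ti(OiPr)4 and i-PrMgCl (Et2O, −45 °C → rt) then place titanium on the vinyl group. Titanium attacks the tethered ester by intramolecular nucleophilic acyl substitution followed by carbonyl addition. This is a known reaction of homoallyl esters. It forms the same two bonds, frees C6–OH and delivers 14.

2. Step 10.
   - What may go wrong: palladium hydride may re-add, moving the exocyclic alkene into the tetrasubstituted C5=C7 position or the prenyl alkene into conjugation. The homoenolate may be protonated to the saturated α-methyl ketone. The C6 carbinol may be oxidised in competition.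
   - Fallback, from 14 back to 15: the enone is unmasked in two polar stages without palladium hydride. Copper-catalysed electrophilic amination of the cyclopropanol (4-benzoyloxymorpholine, Cu(OTf)2 cat., rt) is expected to open the same less substituted bond through a copper homoenolate. It gives the β-morpholinomethyl ketone F2.
   - MeI converts F2 to the N-methylmorpholinium iodide F3, and aqueous NaHCO3 triggers the classical Mannich-base elimination to 15.

3. Step 15.
   - What may go wrong: regioselectivity may be poor through hydrogen abstraction from the geminal methyl groups instead of C9. The tiglate may undergo slow secondary photooxygenation on prolonged irradiation.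
   - Fallback, from 20 back to 21: C11–O is fixed by ionic Markovnikov chemistry. Bromohydroperoxidation of the only electron-rich alkene (1,3-dibromo-5,5-dimethylhydantoin, anhydrous H2O2 in Et2O, −40 °C) gives the C10-bromo C11-hydroperoxide F4.
   - In F4 the bromide is β to C8=O, so Et3N (CH2Cl2, −20 °C) removes HBr by an E1cB path across C9–C10 and gives the E-enone 21.

**Further compounds**
F1 | step 9 | (1S,2S,6S)-2-(tert-butyldimethylsilyloxy)-6-ethenyl-3-methylcyclohex-3-en-1-yl 4-methylpent-3-enoate | C=C[C@@H]1CC=C(C)[C@H](O[Si](C)(C)C(C)(C)C)[C@H]1OC(=O)CC=C(C)C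
F2 | step 10 | β-morpholinomethyl ketone (C7 bears CH2-morpholine; C8 ketone; ring as in 14) | CC(C)=CCC(=O)[C@@H](CN1CCOCC1)[C@@H]2CC=C(C)[C@H](O[Si](C)(C)C(C)(C)C)[C@H]2O
F3 | step 10 | N-methylmorpholinium iodide of F2 | CC(C)=CCC(=O)[C@@H](C[N+]1(C)CCOCC1)[C@@H]2CC=C(C)[C@H](O[Si](C)(C)C(C)(C)C)[C@H]2O.[I-]
F4 | step 15 | C10-bromo C11-hydroperoxide of 20 (C10 epimers) | C=C(C(=O)CC(Br)C(C)(C)OO)[C@@H]1C[C@@H]2O[C@]2(C)C(=O)[C@H]1OC(=O)/C(C)=C/C
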